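Abietane numbering is used (ring B: C5–C10; quinone ring C: C8, C9, C11–C14). Ring C is cut at C8–C14 and C11–C12 into a ring B dienol ether and isopropylmalonyl dichloride. The key step exploits the vinylogy of ring B: the C7 ketone makes C8 and the exocyclic C11 methylene on C9 a 1,3-bis-nucleophile, and C12–C13–C14 is a malonyl unit. One [3+3] operation closes ring C as a resorcinol; its C11–H is oxidised last. The precursor, a 3-methylidenecyclohexanone carrying both stereocentres, comes from (R)-carvone, whose isopropenyl group is spent as the C7 oxygen.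

Key step: step 8

Remark: 2-(propan-2-yl)propanedioyl dichloride is assumed not to be a catalogue item and is therefore made in step 7 from the commercial acid.

Step 1
Reactants: 1 (R)-(−)-carvone
Product: 4 (1R)-4-methyl-5-oxocyclohex-3-en-1-yl acetate, via methoxy hydroperoxide 2 (not isolated), via peroxyacetate 3 (not isolated)
Conditions: O3 (1 equiv, dye end point), CH2Cl2/MeOH, −78 °C; then Ac2O, Et3N, DMAP (cat.), 0 °C → rt
Reagents that add atoms: ozone, O=[O+][O-]
Why: Ozonolysis in methanol should cleave only the electron-rich isopropenyl alkene (the enone alkene is deactivated), and acetylation of the methoxy hydroperoxide triggers the Criegee rearrangement, in which the ring carbon migrates to oxygen with retention, so the carvone stereocentre becomes the C7 acetoxy carbon.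

Step 2
Reactants: 4 (1R)-4-methyl-5-oxocyclohex-3-en-1-yl acetate
Product: 5 (1R,5S)-4-methyl-5-(prop-1-en-2-yl)-3-[(trimethylsilyl)oxy]cyclohex-3-en-1-yl acetate
Conditions: CH2=C(CH3)MgBr, CuBr·SMe2 (10 mol%), Me3SiCl, THF, −78 °C; Et3N, cold aq. NaHCO3
Reagents that add atoms: isopropenylmagnesium bromide, CC(=C)[Mg]Br; chlorotrimethylsilane, C[Si](C)(C)Cl
Why: Chlorotrimethylsilane-accelerated copper-catalysed conjugate addition of the Grignard reagent should occur by axial attack anti to the C7 acetoxy group (trans-3,5 selectivity of 5-oxygenated cyclohexenones), which sets C5, and the enolate is trapped at once as the regiodefined silyl enol ether so that acetate is not eliminated.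

Step 3
Reactants: 5 (1R,5S)-4-methyl-5-(prop-1-en-2-yl)-3-[(trimethylsilyl)oxy]cyclohex-3-en-1-yl acetate; 6 methyl acrylate
Product: 8 methyl 3-[(1S,2S,4R)-4-(acetyloxy)-1-methyl-6-oxo-2-(prop-1-en-2-yl)cyclohexyl]propanoate, via titanium ester enolate 7 (not isolated)
Conditions: TiCl4 (1.1 equiv), CH2Cl2, −78 °C; aq. NaHCO3
Reagents that add atoms: none
Why: In this Mukaiyama–Michael addition the TiCl4-activated acrylate should approach C10 of the enol ether on the face anti to the neighbouring pseudoaxial isopropenyl group, which sets the quaternary centre with the ester chain trans and the methyl group cis to isopropenyl, and the base-free conditions spare the β-acetoxy ketone.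

Step 4
Reactants: 8 methyl 3-[(1S,2S,4R)-4-(acetyloxy)-1-methyl-6-oxo-2-(prop-1-en-2-yl)cyclohexyl]propanoate
Product: 9 methyl 3-[(1S,2S,4R)-4-(acetyloxy)-1-methyl-6-methylidene-2-(prop-1-en-2-yl)cyclohexyl]propanoate
Conditions: Zn, CH2Br2, TiCl4, THF/CH2Cl2, 0 °C → rt
Reagents that add atoms: dibromomethane, BrCBr
Why: The Takai–Lombardo methylenation uses a non-basic zinc–titanium methylene reagent that should convert the hindered, enolisable ketone into the C9=C11 methylidene group without touching the esters or eliminating the β-acetoxy group.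

Step 5
Reactants: 9 methyl 3-[(1S,2S,4R)-4-(acetyloxy)-1-methyl-6-methylidene-2-(prop-1-en-2-yl)cyclohexyl]propanoate
Product: 10 methyl 3-[(1S,2S,4R)-4-hydroxy-1-methyl-6-methylidene-2-(prop-1-en-2-yl)cyclohexyl]propanoate
Conditions: K2CO3 (cat.), MeOH, rt
Reagents that add atoms: none
Why: Base-catalysed transesterification with methanol removes the acetate while the methyl ester only exchanges with the solvent, and with the ketone gone no β-elimination is possible.

Step 6
Reactants: 10 methyl 3-[(1S,2S,4R)-4-hydroxy-1-methyl-6-methylidene-2-(prop-1-en-2-yl)cyclohexyl]propanoate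
Product: 11 methyl 3-[(1S,2S)-1-methyl-6-methylidene-4-oxo-2-(prop-1-en-2-yl)cyclohexyl]propanoate
Conditions: Dess–Martin periodinane, NaHCO3, CH2Cl2, 0 °C; used without chromatography
Reagents that add atoms: none
Why: Buffered Dess–Martin oxidation should turn the homoallylic alcohol into the β,γ-unsaturated ketone under neutral conditions that do not move the exocyclic double bond into conjugation.

Step 7
Reactants: 12 2-(propan-2-yl)propanedioic acid (isopropylmalonic acid)
Product: 13 2-(propan-2-yl)propanedioyl dichloride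
Conditions: SOCl2, DMF (cat.), 50 °C; distillation
Reagents that add atoms: thionyl chloride, O=S(Cl)Cl
Why: Acyl chloride formation from a malonic acid with thionyl chloride (DMF catalysis) is routine, and the dichloride is purified by distillation.

Step 8
Reactants: 11 methyl 3-[(1S,2S)-1-methyl-6-methylidene-4-oxo-2-(prop-1-en-2-yl)cyclohexyl]propanoate; 13 2-(propan-2-yl)propanedioyl dichloride
Product: 16 methyl 3-[(1S,2S)-5,7-dihydroxy-1-methyl-4-oxo-6-(propan-2-yl)-2-(prop-1-en-2-yl)-1,2,3,4-tetrahydronaphthalen-1-yl]propanoate, via silyl dienol ether 14 (not isolated), via keto acid chloride 15 (not isolated)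
Conditions: Me3SiOTf, Et3N, CH2Cl2, −78 → 0 °C; then slow addition to 13, CH2Cl2, −78 °C → rt; then Et3N, rt; aq. HCl/MeOH work-up
Reagents that add atoms: none
Why: Proposed new method: soft enolisation of 11 at the doubly activated C8 methylene gives the through-conjugated silyl dienol ether 14, whose unhindered terminal carbon C11 is acylated by one acyl chloride of 13 (C11–C12); the resulting β-keto acid chloride 15 loses HCl to an acylketene whose enol is a dienylketene (C8=C9–C11=C12–C13=C14=O), which closes the C8–C14 bond and tautomerises to the resorcinol. The closest known reaction types are the Effenberger cyclocondensation of enol ethers with malonyl dichlorides, the [3+3] cyclisation of bis-silyl dienol ethers with 1,3-dielectrophiles and the dienylketene ring closure of the Danheiser benzannulation. Ring C closes by a thermal six-electron electrocyclisation (equivalent to a 6-exo-trig C-acylation of the C7 dienol at C8), driven by aromatisation. No stereocentre is formed, and C5 and C10 carry no acidic hydrogen that the conditions could epimerise. The step needs acylation of 14 at C11 and not at C8 or oxygen, which the exocyclic CH2 should secure because C8 lies between the silyloxy carbon and the fully substituted C9, and it needs ring closure on carbon and not on oxygen, which is secured because after acylation at C11 only C8 can reach C14 through a six-membered ring.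

Step 9
Reactants: 16 methyl 3-[(1S,2S)-5,7-dihydroxy-1-methyl-4-oxo-6-(propan-2-yl)-2-(prop-1-en-2-yl)-1,2,3,4-tetrahydronaphthalen-1-yl]propanoate
Product: 17 methyl 3-[(1S,2S)-7-hydroxy-1-methyl-4,5,8-trioxo-6-(propan-2-yl)-2-(prop-1-en-2-yl)-1,2,3,4,5,8-hexahydronaphthalen-1-yl]propanoate (target)
Conditions: (KSO3)2NO, KH2PO4, acetone/H2O, rt
Reagents that add atoms: potassium nitrosodisulfonate (Fremy's salt), [K+].[K+].[O]N(S(=O)(=O)[O-])S(=O)(=O)[O-]
Why: In this Teuber oxidation the nitrosodisulfonate radical should oxidise the resorcinol at C11, the only free ring position (ortho to the C12 hydroxyl and para to the C14 hydroxyl), and the product settles as the 2-hydroxy-1,4-quinone tautomer, while alkenes, ketone and ester are inert to the reagent.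

Compound list
1 | (R)-(−)-carvone, (5R)-2-methyl-5-(prop-1-en-2-yl)cyclohex-2-en-1-one | CC1=CC[C@H](CC1=O)C(C)=C | starting material
2 | (5R)-5-(1-hydroperoxy-1-methoxyethyl)-2-methylcyclohex-2-en-1-one (mixture at the side-chain carbon) | CC1=CC[C@H](CC1=O)C(C)(OC)OO | intermediate
3 | 1-methoxy-1-[(1R)-4-methyl-5-oxocyclohex-3-en-1-yl]ethyl ethaneperoxoate | CC1=CC[C@H](CC1=O)C(C)(OC)OOC(C)=O | intermediate
4 | (1R)-4-methyl-5-oxocyclohex-3-en-1-yl acetate | CC1=CC[C@H](CC1=O)OC(C)=O | intermediate
5 | (1R,5S)-4-methyl-5-(prop-1-en-2-yl)-3-[(trimethylsilyl)oxy]cyclohex-3-en-1-yl acetate | CC1=C(O[Si](C)(C)C)C[C@H](OC(C)=O)C[C@H]1C(C)=C | intermediate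
6 | methyl acrylate | C=CC(=O)OC | starting material
7 | trichlorotitanium enolate of the methyl ester group of 8 | COC(O[Ti](Cl)(Cl)Cl)=CC[C@]1(C)C(=O)C[C@H](OC(C)=O)C[C@H]1C(C)=C | intermediate
8 | methyl 3-[(1S,2S,4R)-4-(acetyloxy)-1-methyl-6-oxo-2-(prop-1-en-2-yl)cyclohexyl]propanoate | COC(=O)CC[C@]1(C)C(=O)C[C@H](OC(C)=O)C[C@H]1C(C)=C | intermediate
9 | methyl 3-[(1S,2S,4R)-4-(acetyloxy)-1-methyl-6-methylidene-2-(prop-1-en-2-yl)cyclohexyl]propanoate | COC(=O)CC[C@]1(C)C(=C)C[C@H](OC(C)=O)C[C@H]1C(C)=C | intermediate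
10 | methyl 3-[(1S,2S,4R)-4-hydroxy-1-methyl-6-methylidene-2-(prop-1-en-2-yl)cyclohexyl]propanoate | COC(=O)CC[C@]1(C)C(=C)C[C@H](O)C[C@H]1C(C)=C | intermediate
11 | methyl 3-[(1S,2S)-1-methyl-6-methylidene-4-oxo-2-(prop-1-en-2-yl)cyclohexyl]propanoate | COC(=O)CC[C@]1(C)C(=C)CC(=O)C[C@H]1C(C)=C | intermediate
12 | 2-(propan-2-yl)propanedioic acid | CC(C)C(C(=O)O)C(=O)O | starting material
13 | 2-(propan-2-yl)propanedioyl dichloride | CC(C)C(C(=O)Cl)C(=O)Cl | intermediate
14 | methyl 3-[(1S,6S)-1-methyl-2-methylidene-6-(prop-1-en-2-yl)-4-[(trimethylsilyl)oxy]cyclohex-3-en-1-yl]propanoate | COC(=O)CC[C@]1(C)C(=C)C=C(O[Si](C)(C)C)C[C@H]1C(C)=C | intermediate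
15 | methyl 3-[(1S,6S)-2-[4-chloro-2,4-dioxo-3-(propan-2-yl)butyl]-1-methyl-4-oxo-6-(prop-1-en-2-yl)cyclohex-2-en-1-yl]propanoate (mixture at the side-chain carbon) | COC(=O)CC[C@]1(C)C(CC(=O)C(C(C)C)C(=O)Cl)=CC(=O)C[C@H]1C(C)=C | intermediate
16 | methyl 3-[(1S,2S)-5,7-dihydroxy-1-methyl-4-oxo-6-(propan-2-yl)-2-(prop-1-en-2-yl)-1,2,3,4-tetrahydronaphthalen-1-yl]propanoate | COC(=O)CC[C@]1(C)c2cc(O)c(C(C)C)c(O)c2C(=O)C[C@H]1C(C)=C | intermediate
17 | methyl 3-[(1S,2S)-7-hydroxy-1-methyl-4,5,8-trioxo-6-(propan-2-yl)-2-(prop-1-en-2-yl)-1,2,3,4,5,8-hexahydronaphthalen-1-yl]propanoate | C=C(C)[C@@H]1CC(=O)C2=C(C(=O)C(O)=C(C(C)C)C2=O)[C@@]1(C)CCC(=O)OC | target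

Total step count: 9. Longest linear sequence: 8 steps (steps 1–6, 8 and 9); step 7 is a one-step branch.

Steps most likely to fail

Step 8 (proposed new method). What may go wrong: acylation of the dienol ether at C8 or on oxygen instead of at C11, followed by lactonisation to a pyranone or by oligomerisation with the bifunctional chloride, so that ring C does not close on carbon. The fallback uses known chemistry and runs from 8 to 16. Ketone 8 is converted (Tf2O, 2,6-di-tert-butyl-4-methylpyridine) into the enol triflate F1, carbonylated (Pd(OAc)2, PPh3, CO, KOAc, DMF) to the cyclohexenecarboxylic acid F2, and taken through the acid chloride F3 ((COCl)2) to the diazo ketone F4 (CH2N2). Irradiation of F4 with the siloxyalkyne F5 (from ethyl isobutyrate by Kowalski homologation and O-silylation with iPr3SiCl), then heating, is the Danheiser benzannulation (photo-Wolff rearrangement, [2+2] cycloaddition, ring opening, six-electron ring closure). It forms the C8–C14 and C11–C12 bonds in one operation and should give the resorcinol monosilyl ether F6. Methanolysis of the acetate (K2CO3, MeOH) to the benzylic alcohol F7, oxidation (MnO2) to the aryl ketone F8 and desilylation (Bu4NF) return to 16.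

Step 3. What may go wrong: slow carbon–carbon bond formation at the congested tetrasubstituted carbon, so that protodesilylation, acrylate polymerisation or attack on the wrong face take over. The fallback runs from 5 to 8. Mild hydrolysis (citric acid, THF/H2O) gives the ketone F9, which is condensed with (S)-1-phenylethylamine to the imine F10. Its more substituted secondary enamine tautomer should add to methyl acrylate 6 under neutral conditions (aza-ene-type Michael addition of a chiral imine, expected anti to isopropenyl and matched with the auxiliary) to give the imine F11, and hydrolysis with aqueous AcOH returns to 8.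

Step 4. What may go wrong: incomplete methylenation of the hindered carbonyl next to the quaternary carbon, or Lewis-acid-induced loss of the β-acetoxy group. The fallback runs from 8 to 9. Addition of Me3SiCH2Li/CeCl3 (organocerium addition, selective for the ketone over the esters at −78 °C) gives the β-hydroxysilane F12, and acid-induced Peterson elimination (cat. H2SO4, THF) returns to 9.

Further compounds
F1 | step 8 | methyl 3-[(1S,4R,6S)-4-(acetyloxy)-1-methyl-6-(prop-1-en-2-yl)-2-{[(trifluoromethyl)sulfonyl]oxy}cyclohex-2-en-1-yl]propanoate | COC(=O)CC[C@]1(C)C(OS(=O)(=O)C(F)(F)F)=C[C@H](OC(C)=O)C[C@H]1C(C)=C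
F2 | step 8 | (3R,5S,6S)-3-(acetyloxy)-6-(3-methoxy-3-oxopropyl)-6-methyl-5-(prop-1-en-2-yl)cyclohex-1-ene-1-carboxylic acid | COC(=O)CC[C@]1(C)C(C(=O)O)=C[C@H](OC(C)=O)C[C@H]1C(C)=C
F3 | step 8 | acid chloride of F2 | COC(=O)CC[C@]1(C)C(C(=O)Cl)=C[C@H](OC(C)=O)C[C@H]1C(C)=C
F4 | step 8 | diazomethyl ketone from F3 | COC(=O)CC[C@]1(C)C(C(=O)C=[N+]=[N-])=C[C@H](OC(C)=O)C[C@H]1C(C)=C
F5 | step 8 | [(3-methylbut-1-yn-1-yl)oxy]tri(propan-2-yl)silane | CC(C)C#CO[Si](C(C)C)(C(C)C)C(C)C
F6 | step 8 | methyl 3-[(1S,2S,4R)-4-(acetyloxy)-5-hydroxy-1-methyl-6-(propan-2-yl)-2-(prop-1-en-2-yl)-7-{[tri(propan-2-yl)silyl]oxy}-1,2,3,4-tetrahydronaphthalen-1-yl]propanoate | COC(=O)CC[C@]1(C)c2cc(O[Si](C(C)C)(C(C)C)C(C)C)c(C(C)C)c(O)c2[C@H](OC(C)=O)C[C@H]1C(C)=C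
F7 | step 8 | methyl 3-[(1S,2S,4R)-4,5-dihydroxy-1-methyl-6-(propan-2-yl)-2-(prop-1-en-2-yl)-7-{[tri(propan-2-yl)silyl]oxy}-1,2,3,4-tetrahydronaphthalen-1-yl]propanoate | COC(=O)CC[C@]1(C)c2cc(O[Si](C(C)C)(C(C)C)C(C)C)c(C(C)C)c(O)c2[C@H](O)C[C@H]1C(C)=C
F8 | step 8 | methyl 3-[(1S,2S)-5-hydroxy-1-methyl-4-oxo-6-(propan-2-yl)-2-(prop-1-en-2-yl)-7-{[tri(propan-2-yl)silyl]oxy}-1,2,3,4-tetrahydronaphthalen-1-yl]propanoate | COC(=O)CC[C@]1(C)c2cc(O[Si](C(C)C)(C(C)C)C(C)C)c(C(C)C)c(O)c2C(=O)C[C@H]1C(C)=C
F9 | step 3 | (1R,5R)-4-methyl-3-oxo-5-(prop-1-en-2-yl)cyclohexyl acetate (mixture at C4) | CC1C(=O)C[C@H](OC(C)=O)C[C@H]1C(C)=C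
F10 | step 3 | imine of F9 with (S)-1-phenylethylamine | CC1C(=N[C@@H](C)c2ccccc2)C[C@H](OC(C)=O)C[C@H]1C(C)=C
F11 | step 3 | imine of 8 with (S)-1-phenylethylamine | COC(=O)CC[C@]1(C)C(=N[C@@H](C)c2ccccc2)C[C@H](OC(C)=O)C[C@H]1C(C)=C
F12 | step 4 | methyl 3-[(1S,2S,4R)-4-(acetyloxy)-6-hydroxy-1-methyl-2-(prop-1-en-2-yl)-6-[(trimethylsilyl)methyl]cyclohexyl]propanoate (mixture at C6) | COC(=O)CC[C@]1(C)C(O)(C[Si](C)(C)C)C[C@H](OC(C)=O)C[C@H]1C(C)=C
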